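The numbers of this flask are assumed.

Two questions stood on this flask, one on chain length and one on conversion, and I drew both from a single time.

free monomer 27 mM; initiator 0.14 mM; time 2.5 h

    free monomer + initiator → living end + monomer in chains (k1 = 0.045 /M/s)
    free monomer + living end → monomer in chains + living end, rate k2*[living end]*[free monomer] (k2 = 0.51 /M/s)
    monomer in chains + living end → free monomer + living end, rate k3*[living end] as long as [monomer in chains] is above zero (k3 = 0.0013 /s)
    initiator → spent initiator (k4 = 1.4 × 10⁻⁵ /s)

- the average divides the monomer in chains by the number of chains begun, living and dead together
- run time (flask): 2.5 h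

* average number of monomer units in a chain (chains begun, living or dead) at 2.5 h
* part of the free monomer that has reacted at 2.5 h

I asked first where the flask ends. Growth and unzipping both carry c(living end), so free monomer falls towards a floor, the equilibrium monomer concentration:

c(floor) = 0.0013 /s/0.51 /M/s = 2.55 mM

No step consumes a living end, so I set c(living end) to the initiator charge. That gave the relaxation time τ, in which the gap between free monomer and its floor shrinks by the factor e:

τ = 1/(0.51 /M/s · 0.14 mM) = 3.89 h

Reacted part = (1 − 2.55 mM/27 mM) · (1 − exp(−2.5 h/τ)) = 42.9%

Chain length = 42.9% · 27 mM/0.14 mM = 82.8

The weak link was having every living end present from the start. Initiator is used up pseudo-first-order, and the missing ends add up to a delay: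

delay = 1/(0.045 /M/s · 27 mM) = 0.229 h

I ignored initiator decay, whose half-life of 14 h is far longer than that delay. Starting the clock late gave 40.0% and a chain length of 77.2.

The forecast said 78 and 40%, against my 77.2 and 40.0%, and it began from this: “Initiation is essentially finished”.

The simulation gave 78.0 and 39.9%. At 2.50 h in this flask, monomer in chains was still being made 6.37 times faster than it was used up, each step taken net. With τ, this flask at 25.0 h reckons to 90.4% reacted, and the simulation gave 90.4%.

For the neighbour flask with 16 mM of free monomer and the same initiator charge, τ stays, since its formula holds no c(free monomer), while the delay becomes 0.386 h. That gives 35.2% and a chain length of 40.2; the simulation gave 35.2% and 41.2.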